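**Retrosynthetic overview**
- The target is an ursane with ring C opened (8,14-seco). The last disconnection is C11–C12 (sp3–sp2): a ring A/B homoallylic iodide plus a ring D/E (E)-alkenyl iodide, joined by a light-driven nickel cross-electrophile coupling.
- Both halves are cut from one triterpenoid, ursolic acid: C28 acid to methyl, C3 and C11 oxidised, C12 excised by enone cleavage, then the C8–C14 bond broken by retro-Michael scission of the resulting 1,5-keto ester.
- The two enolates released are protonated kinetically: C14–H on the ring D/E ketone, 9α-H plus the exocyclic methylene on the ring A/B ester. C3 is reset by hydride reduction.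
- C12 is put back on the ring D/E ketone as an (E)-iodomethylidene (titanium silylmethylenation, then iododesilylation).
- Ring order: no ring is built. Rings A, B, D and E are bought with their stereocentres; ring C is opened, C12=C13 first and C8–C14 second.

Assumption: atom numbers follow the ursane skeleton (in the drimane names the carbon on C9 is C11 and the exocyclic methylene carbon is C12, which is ursane C26); Cp2Ti(CH2SiMe3)2 is made beforehand from Cp2TiCl2 and Me3SiCH2Li.

**Route**

Step 1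
Reactants: 1 ursolic acid
Product: 2 uvaol (urs-12-ene-3β,28-diol)
Conditions: LiAlH4, THF, reflux
Reagents that add atoms: none
Why: Hydride reduction of the hindered C28 carboxylic acid to the primary alcohol leaves the trisubstituted 12-ene and all stereocentres untouched.

Step 2
Reactants: 2 uvaol
Product: 3 28-iodours-12-en-3β-ol
Conditions: PPh3, I2, imidazole, toluene, 80 °C
Reagents that add atoms: iodine, II
Why: Appel-type iodination is selective for the primary 28-OH over the hindered secondary 3β-OH flanked by the gem-dimethyl carbon.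

Step 3
Reactants: 3 28-iodours-12-en-3β-ol
Product: 4 α-amyrin (urs-12-en-3β-ol)
Conditions: Bu3SnH, AIBN (cat.), toluene, 100 °C
Reagents that add atoms: none
Why: Radical-chain hydrodeiodination turns CH2I into the C28 methyl group, and the primary radical has no productive rearrangement path.

Step 4
Reactants: 4 α-amyrin
Product: 6 urs-12-ene-3,11-dione, via urs-12-en-3-one 5 (not isolated)
Conditions: CrO3, AcOH/H2O, 70 °C
Reagents that add atoms: chromium trioxide, O=[Cr](=O)=O
Why: Chromium trioxide first oxidises the 3-alcohol and then the allylic C11 methylene (allylic oxidation, the classical entry to 11-oxo-amyrins); C3 is flattened on purpose and reset in step 8.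

Step 5
Reactants: 6 urs-12-ene-3,11-dione
Product: 8 3,13-dioxo-12-nor-12,13-secoursan-11-oic acid, via alpha-keto acid 7 (not isolated)
Conditions: RuCl3·xH2O (5 mol%), NaIO4 (6 equiv), EtOAc/MeCN/H2O, 25 °C
Reagents that add atoms: sodium periodate, [Na+].[O-]I(=O)(=O)=O; water, O
Why: RuO4 made in situ cleaves the enone C12=C13 bond and periodate decarboxylates the α-keto acid (oxidative enone cleavage, as in the degradation of steroidal 4-en-3-ones to keto acids), which leaves C13 as a ketone and C11 as the acid of a 1,5-dicarbonyl spanning the C8–C14 bond.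

Step 6
Reactants: 8 3,13-dioxo-12-nor-12,13-secoursan-11-oic acid
Product: 9 methyl 3,13-dioxo-12-nor-12,13-secoursan-11-oate
Conditions: MeI, K2CO3, DMF, 25 °C
Reagents that add atoms: iodomethane, CI
Why: SN2 O-alkylation of the carboxylate gives the ester whose C9–H is acidic enough for the next step.

Step 7
Reactants: 9 methyl 3,13-dioxo-12-nor-12,13-secoursan-11-oate
Product: 13 methyl 3-oxodrim-8(12)-en-11-oate and 14 (2S,4aR,7R,8S,8aR)-2,4a,7,8-tetramethyloctahydronaphthalen-1(2H)-one, via methyl 3-oxodrim-8-en-11-oate 10 (not isolated), via dilithium bis-enolate of the drimenoate 11 (not isolated), via lithium enolate of the decalone 12 (not isolated)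
Conditions: KOtBu (1.2 equiv), THF, 0 to 25 °C; then LiN(iPr)2 (5 equiv), DMPU, −78 °C; then t-BuCO2H, −78 °C, neutral work-up
Reagents that add atoms: none
Why: Proposed new method: tert-butoxide reversibly removes the C9 proton and the ester enolate expels the C13/C14 enolate by E1cB retro-Michael scission of the C8–C14 bond, driven by relief of the strain between the two fully substituted carbons C8 and C14 (closest known type: base-mediated retro-Michael fragmentation of 1,5-dicarbonyls), after which LiN(iPr)2 removes the methyl proton syn to the ester of enoate 10 and holds the decalone as enolate 12, and the bulky acid protonates dienolate 11 at C9 from the α face (anti to the axial C10 methyl; closest known type: deconjugation of β-cyclogeranates to γ-cyclogeranates) and enolate 12 at C14 from the β face (anti to the axial C19 branch on C18), which sets 9α-H, the exocyclic methylene and the less stable 14α-methyl centre while the cis ring fusion at C18 stays as bought.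

Step 8
Reactants: 13 methyl 3-oxodrim-8(12)-en-11-oate
Product: 15 drim-8(12)-ene-3β,11-diol
Conditions: LiAlH4, THF, −20 to 0 °C
Reagents that add atoms: none
Why: Hydride reduction converts the ester to the C11 carbinol and the C3 ketone to the equatorial 3β-alcohol, because hydride arrives axially from the α face, anti to the axial 4β- and 10β-methyl groups (substrate control).

Step 9
Reactants: 15 drim-8(12)-ene-3β,11-diol
Product: 16 11-iododrim-8(12)-en-3β-ol
Conditions: PPh3, I2, imidazole, CH2Cl2, 0 °C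
Reagents that add atoms: iodine, II
Why: Appel iodination takes the primary C11 alcohol and leaves the hindered secondary 3β-OH, the same selectivity as in step 2.

Step 10
Reactants: 14 (2S,4aR,7R,8S,8aR)-2,4a,7,8-tetramethyloctahydronaphthalen-1(2H)-one
Product: 17 trimethyl{(E)-[(2S,4aR,7R,8S,8aR)-2,4a,7,8-tetramethyloctahydronaphthalen-1(2H)-ylidene]methyl}silane
Conditions: Cp2Ti(CH2SiMe3)2, toluene, 100 °C
Reagents that add atoms: bis(cyclopentadienyl)bis[(trimethylsilyl)methyl]titanium, C[Si](C)(C)C[Ti](C[Si](C)(C)C)(C1C=CC=C1)C1C=CC=C1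
Why: Petasis-type titanium alkylidenation is non-basic and so does not epimerise C14, and in the oxatitanacyclobutane the silyl group sits away from the C18 flank, which is shielded by the 19β-methyl and the quaternary C17, giving the E alkene with silicon cis to C14.

Step 11
Reactants: 17 the (E)-vinylsilane
Product: 18 (2S,4aR,7R,8S,8aR)-1-[(E)-iodomethylidene]-2,4a,7,8-tetramethyldecahydronaphthalene
Conditions: N-iodosuccinimide, (CF3)2CHOH, 0 °C
Reagents that add atoms: N-iodosuccinimide, O=C1CCC(=O)N1I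
Why: Electrophilic iododesilylation (ipso attack, β-silyl cation at tertiary C13, loss of silicon) replaces silicon by iodine with retention of the alkene geometry.

Step 12
Reactants: 16 11-iododrim-8(12)-en-3β-ol; 18 the (E)-alkenyl iodide
Product: 19 (12E)-8,14-secoursa-8(26),12-dien-3β-ol (CNP0141247.1)
Conditions: NiBr2(dme) (10 mol%), 4,4′-di-tert-butyl-2,2′-bipyridine, Ir[dF(CF3)ppy]2(dtbbpy)PF6 (1 mol%), Hantzsch ester, Na2CO3, DMA, 450 nm LEDs, 25 °C
Reagents that add atoms: none
Why: Nickel/photoredox reductive cross-electrophile coupling forms the C11–C12 bond: the photocatalyst and Hantzsch ester turn nickel over, oxidative addition of 18 at zerovalent nickel keeps the E geometry, the C11 radical from 16 is captured and reductive elimination follows, with the free 3β-OH tolerated.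

**Compound list**

1 | ursolic acid (3β-hydroxyurs-12-en-28-oic acid) | C[C@@H]1CC[C@@]2(CC[C@@]3(C(=CC[C@H]4[C@]3(CC[C@@H]5[C@@]4(CC[C@@H](C5(C)C)O)C)C)[C@@H]2[C@H]1C)C)C(=O)O | starting material
2 | uvaol (urs-12-ene-3β,28-diol) | C[C@@H]1CC[C@@]2(CC[C@@]3(C(=CC[C@H]4[C@]3(CC[C@@H]5[C@@]4(CC[C@@H](C5(C)C)O)C)C)[C@@H]2[C@H]1C)C)CO | intermediate
3 | 28-iodours-12-en-3β-ol | C[C@@H]1CC[C@@]2(CC[C@@]3(C(=CC[C@H]4[C@]3(CC[C@@H]5[C@@]4(CC[C@@H](C5(C)C)O)C)C)[C@@H]2[C@H]1C)C)CI | intermediate
4 | α-amyrin (urs-12-en-3β-ol) | C[C@@H]1CC[C@@]2(CC[C@@]3(C(=CC[C@H]4[C@]3(CC[C@@H]5[C@@]4(CC[C@@H](C5(C)C)O)C)C)[C@@H]2[C@H]1C)C)C | intermediate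
5 | urs-12-en-3-one | C[C@@H]1CC[C@@]2(CC[C@@]3(C(=CC[C@H]4[C@]3(CC[C@@H]5[C@@]4(CCC(=O)C5(C)C)C)C)[C@@H]2[C@H]1C)C)C | intermediate (not isolated)
6 | urs-12-ene-3,11-dione | C[C@@H]1CC[C@@]2(CC[C@@]3(C(=CC(=O)[C@H]4[C@]3(CC[C@@H]5[C@@]4(CCC(=O)C5(C)C)C)C)[C@@H]2[C@H]1C)C)C | intermediate
7 | 3,11,13-trioxo-12,13-secoursan-12-oic acid (α-keto acid, ring C opened) | OC(=O)C(=O)[C@@H]1[C@@]2(C)CCC(=O)C(C)(C)[C@@H]2CC[C@@]1(C)[C@@]3(C)C(=O)[C@@H]4[C@@H](C)[C@H](C)CC[C@]4(C)CC3 | intermediate (not isolated)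
8 | 3,13-dioxo-12-nor-12,13-secoursan-11-oic acid (CO2H on C9, ketone at C13, C8–C14 bond intact) | OC(=O)[C@@H]1[C@@]2(C)CCC(=O)C(C)(C)[C@@H]2CC[C@@]1(C)[C@@]3(C)C(=O)[C@@H]4[C@@H](C)[C@H](C)CC[C@]4(C)CC3 | intermediate
9 | methyl 3,13-dioxo-12-nor-12,13-secoursan-11-oate | COC(=O)[C@@H]1[C@@]2(C)CCC(=O)C(C)(C)[C@@H]2CC[C@@]1(C)[C@@]3(C)C(=O)[C@@H]4[C@@H](C)[C@H](C)CC[C@]4(C)CC3 | intermediate
10 | methyl 3-oxodrim-8-en-11-oate (5α, 10β-methyl) | COC(=O)C1=C(C)CC[C@H]2C(C)(C)C(=O)CC[C@]12C | intermediate (not isolated)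
11 | dilithium bis-enolate of 10 (C2=C3–OLi and the 8(12),9(11)-dienolate) | C=C1CC[C@H]2C(C)(C)C(O[Li])=CC[C@]2(C)C1=C(OC)O[Li] | intermediate (not isolated)
12 | lithium enolate of 14 (C13–OLi, C13=C14) | [Li]OC1=C(C)CC[C@@]2(C)CC[C@@H](C)[C@H](C)[C@@H]12 | intermediate (not isolated)
13 | methyl 3-oxodrim-8(12)-en-11-oate (5α, 9α-H, 10β-methyl) | C=C1CC[C@H]2C(C)(C)C(=O)CC[C@]2(C)[C@H]1C(=O)OC | intermediate
14 | (2S,4aR,7R,8S,8aR)-2,4a,7,8-tetramethyloctahydronaphthalen-1(2H)-one (rings D/E; ursane C13 ketone, 14α-methyl, 17β-methyl, 18β-H, 19β-methyl, 20α-methyl) | O=C1[C@@H]2[C@@H](C)[C@H](C)CC[C@]2(C)CC[C@@H]1C | intermediate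
15 | drim-8(12)-ene-3β,11-diol | C=C1CC[C@H]2C(C)(C)[C@@H](O)CC[C@]2(C)[C@H]1CO | intermediate
16 | 11-iododrim-8(12)-en-3β-ol | C=C1CC[C@H]2C(C)(C)[C@@H](O)CC[C@]2(C)[C@H]1CI | intermediate
17 | trimethyl{(E)-[(2S,4aR,7R,8S,8aR)-2,4a,7,8-tetramethyloctahydronaphthalen-1(2H)-ylidene]methyl}silane | C[Si](C)(C)/C=C1/[C@@H]2[C@@H](C)[C@H](C)CC[C@]2(C)CC[C@@H]1C | intermediate
18 | (2S,4aR,7R,8S,8aR)-1-[(E)-iodomethylidene]-2,4a,7,8-tetramethyldecahydronaphthalene | I/C=C1/[C@@H]2[C@@H](C)[C@H](C)CC[C@]2(C)CC[C@@H]1C | intermediate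
19 | (12E)-8,14-secoursa-8(26),12-dien-3β-ol (CNP0141247.1) | C=C1CC[C@H]2C(C)(C)[C@@H](O)CC[C@]2(C)[C@H]1C/C=C1/[C@@H]2[C@@H](C)[C@H](C)CC[C@]2(C)CC[C@@H]1C | target

**Totals**

Total step count: 12. Longest linear sequence: 10 steps (1–7, 8, 9, 12; the other branch 1–7, 10, 11, 12 is equally long).

**Three steps most likely to fail**

Step 5 (oxidative cleavage of the hindered enone). The fallback sets out from 6 and comes back at 8. Nucleophilic epoxidation of the enone with H2O2/NaOH gives 12α,13α-epoxyursane-3,11-dione F1. Treatment with H5IO6 in aqueous dioxane hydrolyses the epoxy ketone and cleaves both the C11–C12 and C12–C13 bonds, C12 leaving as formic acid, to give keto acid 8.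

Step 7 (the proposed new step). The fallback uses known photochemistry; it sets out from 9 and comes back at 13 and 14. Selective ketalisation of the less hindered C3 ketone (ethylene glycol, pyridinium p-toluenesulfonate) gives methyl 3,3-ethylenedioxy-13-oxo-12-nor-12,13-secoursan-11-oate F2. Irradiation (λ > 290 nm, benzene/t-BuOH) brings about a Norrish type 2 photoelimination: the excited C13 ketone abstracts the activated γ-hydrogen at C9, the 1,4-biradical cleaves the C8–C14 bond, and the enol ketonises under neutral conditions to 14. The left half appears as methyl 3,3-ethylenedioxydrim-8-en-11-oate F3. Classical deconjugation of F3 (LiN(iPr)2, then kinetic protonation) gives methyl 3,3-ethylenedioxydrim-8(12)-en-11-oate F4, and mild aqueous acid removes the ketal to give 13.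

Step 12 (the coupling of a hindered exocyclic alkenyl iodide with a β-branched iodide). The fallback sets out from 16 and 18 and comes back at 19. Silylation of 16 (Et3SiCl, imidazole) gives 11-iodo-3β-(triethylsilyloxy)drim-8(12)-ene F5. Zinc insertion (Zn dust, LiCl, THF) gives the alkylzinc iodide F6. Negishi coupling with 18 under Pd(dppf)Cl2 catalysis, which retains alkene geometry, gives the triethylsilyl ether of the target F7, and Bu4NF then frees the alcohol to give 19.

**Further compounds**

F1 | step 5 | 12α,13α-epoxyursane-3,11-dione | C[C@@H]1CC[C@@]2(CC[C@@]3([C@]7(O[C@H]7C(=O)[C@H]4[C@]3(CC[C@@H]5[C@@]4(CCC(=O)C5(C)C)C)C)[C@@H]2[C@H]1C)C)C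
F2 | step 7 | methyl 3,3-ethylenedioxy-13-oxo-12-nor-12,13-secoursan-11-oate | COC(=O)[C@@H]1[C@@]2(C)CCC6(OCCO6)C(C)(C)[C@@H]2CC[C@@]1(C)[C@@]3(C)C(=O)[C@@H]4[C@@H](C)[C@H](C)CC[C@]4(C)CC3
F3 | step 7 | methyl 3,3-ethylenedioxydrim-8-en-11-oate | COC(=O)C1=C(C)CC[C@H]2C(C)(C)C3(OCCO3)CC[C@]12C
F4 | step 7 | methyl 3,3-ethylenedioxydrim-8(12)-en-11-oate | C=C1CC[C@H]2C(C)(C)C3(OCCO3)CC[C@]2(C)[C@H]1C(=O)OC
F5 | step 12 | 11-iodo-3β-(triethylsilyloxy)drim-8(12)-ene | C=C1CC[C@H]2C(C)(C)[C@@H](O[Si](CC)(CC)CC)CC[C@]2(C)[C@H]1CI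
F6 | step 12 | [3β-(triethylsilyloxy)drim-8(12)-en-11-yl]zinc iodide | C=C1CC[C@H]2C(C)(C)[C@@H](O[Si](CC)(CC)CC)CC[C@]2(C)[C@H]1C[Zn]I
F7 | step 12 | (12E)-3β-(triethylsilyloxy)-8,14-secoursa-8(26),12-diene | C=C1CC[C@H]2C(C)(C)[C@@H](O[Si](CC)(CC)CC)CC[C@]2(C)[C@H]1C/C=C1/[C@@H]2[C@@H](C)[C@H](C)CC[C@]2(C)CC[C@@H]1C
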